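The γ-butyrolactone ring (O1, C2 carbonyl, C3 carbinol, C4, C5) is closed at C4–C5: the OCH2 carbon C5 and the β-carbon C4, two acceptor-type positions, are united by 5-exo-trig cyclization of an (acyloxy)methyl radical onto an (E)-styrene. Because C4 carries the 4-hydroxy-3,5-dimethoxybenzyl group, that aryl ring sits on the alkene terminus of the precursor, stabilises the cyclised radical and fixes the regiochemistry, while the quaternary C3 carbinol, set earlier by an auxiliary-controlled benzyl Grignard addition to an arylidenepyruvate, steers the new C4 stereocentre. The precursor is an open-chain iodomethyl 2-benzyl-2-hydroxy-4-arylbut-3-enoate; one operation creates ring, C–C bond, C4 stereocentre and benzylic CH2.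

Key step: step 8

Remark (assumption): the benzyl Grignard reagent is taken to attack the α-keto ester on the face left open by the phenyl group of the auxiliary, as in other additions to 8-phenylmenthyl α-keto esters; with the (1S,2R,5S) auxiliary this corresponds to the (S) carbinol.

Step 1
Reactants: 1 4-(benzyloxy)-3,5-dimethoxybenzaldehyde; 2 pyruvic acid
Product: 3 (E)-4-[4-(benzyloxy)-3,5-dimethoxyphenyl]-2-oxobut-3-enoic acid
Conditions: KOH, MeOH, 0 °C → rt; then aq. HCl
Reagents that add atoms: none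
Why: Claisen–Schmidt (crossed aldol) condensation of a non-enolisable aldehyde with the pyruvate methyl group should give the conjugated (E)-arylidenepyruvic acid after dehydration, with no stereocentre formed.

Step 2
Reactants: 3 (E)-4-[4-(benzyloxy)-3,5-dimethoxyphenyl]-2-oxobut-3-enoic acid; 4 (+)-8-phenylmenthol [(1S,2R,5S)-5-methyl-2-(2-phenylpropan-2-yl)cyclohexan-1-ol]
Product: 5 (1S,2R,5S)-8-phenylmenthyl (E)-4-[4-(benzyloxy)-3,5-dimethoxyphenyl]-2-oxobut-3-enoate
Conditions: DCC, DMAP (cat.), CH2Cl2, 0 °C → rt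
Reagents that add atoms: none
Why: Steglich esterification should acylate the hindered secondary alcohol with the α-keto acid and installs the auxiliary whose phenyl group shields one face of the keto carbonyl.

Step 3
Reactants: 6 [4-(benzyloxy)-3-methoxyphenyl]methanol
Product: 7 1-(benzyloxy)-4-(chloromethyl)-2-methoxybenzene
Conditions: SOCl2, CH2Cl2, 0 °C → rt
Reagents that add atoms: thionyl chloride, O=S(Cl)Cl
Why: Chlorination of an electron-rich benzylic alcohol through its chlorosulfite should be fast and clean, and the chloride is used without storage.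

Step 4
Reactants: 5 (1S,2R,5S)-8-phenylmenthyl (E)-4-[4-(benzyloxy)-3,5-dimethoxyphenyl]-2-oxobut-3-enoate; 7 1-(benzyloxy)-4-(chloromethyl)-2-methoxybenzene
Product: 9 (1S,2R,5S)-8-phenylmenthyl (S,E)-2-[4-(benzyloxy)-3-methoxybenzyl]-4-[4-(benzyloxy)-3,5-dimethoxyphenyl]-2-hydroxybut-3-enoate, via benzylic Grignard reagent 8 (not isolated)
Conditions: Mg turnings, THF, 0 °C (slow addition of 7, dilute); then 5, THF, −78 °C; H2O quench
Reagents that add atoms: none
Why: Auxiliary-controlled Grignard 1,2-addition to an α-keto ester (Prelog-type shielding model) should deliver the benzyl group to the keto face not covered by the auxiliary phenyl ring and so set the (S) quaternary carbinol, the minor diastereomeric ester being removable by chromatography.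

Step 5
Reactants: 9 (1S,2R,5S)-8-phenylmenthyl (S,E)-2-[4-(benzyloxy)-3-methoxybenzyl]-4-[4-(benzyloxy)-3,5-dimethoxyphenyl]-2-hydroxybut-3-enoate
Product: 10 (S,E)-2-[4-(benzyloxy)-3-methoxybenzyl]-4-[4-(benzyloxy)-3,5-dimethoxyphenyl]-2-hydroxybut-3-enoic acid
Conditions: KOH, MeOH/THF/H2O, 60 °C; then cold 1 M HCl to pH 3–4, immediate extraction
Reagents that add atoms: potassium hydroxide, [K+].[OH-]
Why: Saponification should free the acid and return the auxiliary, and the quaternary carbinol has no α-hydrogen and cannot epimerise.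

Step 6
Reactants: 10 (S,E)-2-[4-(benzyloxy)-3-methoxybenzyl]-4-[4-(benzyloxy)-3,5-dimethoxyphenyl]-2-hydroxybut-3-enoic acid
Product: 11 chloromethyl (S,E)-2-[4-(benzyloxy)-3-methoxybenzyl]-4-[4-(benzyloxy)-3,5-dimethoxyphenyl]-2-hydroxybut-3-enoate
Conditions: ClCH2OSO2Cl, NaHCO3, Bu4NHSO4 (cat.), CH2Cl2/H2O, rt
Reagents that add atoms: chloromethyl chlorosulfate, ClCOS(=O)(=O)Cl
Why: Phase-transfer O-alkylation of the carboxylate should displace chlorosulfate selectively over chloride, while the tertiary hydroxyl is not deprotonated by bicarbonate and stays free.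

Step 7
Reactants: 11 chloromethyl (S,E)-2-[4-(benzyloxy)-3-methoxybenzyl]-4-[4-(benzyloxy)-3,5-dimethoxyphenyl]-2-hydroxybut-3-enoate
Product: 12 iodomethyl (S,E)-2-[4-(benzyloxy)-3-methoxybenzyl]-4-[4-(benzyloxy)-3,5-dimethoxyphenyl]-2-hydroxybut-3-enoate
Conditions: NaI, acetone, rt, dark; used at once
Reagents that add atoms: sodium iodide, [Na+].[I-]
Why: Finkelstein exchange, driven by precipitation of NaCl, should give the iodide, whose abstraction by a stannyl radical outruns stannyl addition to the styrene.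

Step 8
Reactants: 12 iodomethyl (S,E)-2-[4-(benzyloxy)-3-methoxybenzyl]-4-[4-(benzyloxy)-3,5-dimethoxyphenyl]-2-hydroxybut-3-enoate
Product: 13 (3S,4S)-3-[4-(benzyloxy)-3-methoxybenzyl]-4-[4-(benzyloxy)-3,5-dimethoxybenzyl]-3-hydroxydihydrofuran-2(3H)-one
Conditions: Bu3SnH, AIBN (cat.), PhH, reflux, slow addition by syringe pump, high dilution
Reagents that add atoms: none
Why: Bu3Sn• abstracts iodine from 12 to give the (acyloxy)methyl radical, which through the minor s-cis ester rotamer adds to C4 of the styrene; the resulting benzylic radical, stabilised by the electron-rich aryl ring, takes hydrogen from Bu3SnH and carries the chain. The closest known reaction type is the tin hydride ring closure of (alkenoyloxy)methyl radicals from halomethyl alkenoates to γ-lactones, a reductive radical cyclization. The lactone ring closes in the 5-exo-trig mode, the C4–C5 bond being the one formed. The new C4 stereocentre is controlled by the adjacent quaternary C3 in a Beckwith–Houk-type transition state: the larger arylmethyl group on C3 sits pseudo-equatorial and the alkene terminus turns to the face of the small free hydroxyl, so the two benzyl groups should end up trans (3S,4S). The step needs 5-exo over 6-endo regioselectivity, secured by the aryl group on the distal alkene carbon, and ring closure ahead of hydrogen transfer or a 1,5-hydrogen shift from the C3 benzylic CH2, secured by high dilution, slow stannane addition and the fast styrene acceptor.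

Step 9
Reactants: 13 (3S,4S)-3-[4-(benzyloxy)-3-methoxybenzyl]-4-[4-(benzyloxy)-3,5-dimethoxybenzyl]-3-hydroxydihydrofuran-2(3H)-one
Product: 14 (3S,4S)-3-hydroxy-3-(4-hydroxy-3-methoxybenzyl)-4-(4-hydroxy-3,5-dimethoxybenzyl)dihydrofuran-2(3H)-one
Conditions: H2 (1 atm), 10% Pd/C, EtOAc/EtOH, rt
Reagents that add atoms: none
Why: Hydrogenolysis of the two aryl benzyl ethers should leave the lactone and the non-benzylic tertiary alcohol untouched, so both stereocentres are preserved.

Compound list
1 | 4-(benzyloxy)-3,5-dimethoxybenzaldehyde | COc1cc(C=O)cc(OC)c1OCc1ccccc1 | starting material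
2 | pyruvic acid | CC(=O)C(=O)O | starting material
3 | (E)-4-[4-(benzyloxy)-3,5-dimethoxyphenyl]-2-oxobut-3-enoic acid | COc1cc(/C=C/C(=O)C(=O)O)cc(OC)c1OCc1ccccc1 | intermediate
4 | (+)-8-phenylmenthol, (1S,2R,5S)-5-methyl-2-(2-phenylpropan-2-yl)cyclohexan-1-ol | O[C@H]1C[C@@H](C)CC[C@@H]1C(C)(C)c1ccccc1 | starting material
5 | (1S,2R,5S)-8-phenylmenthyl (E)-4-[4-(benzyloxy)-3,5-dimethoxyphenyl]-2-oxobut-3-enoate | COc1cc(/C=C/C(=O)C(=O)O[C@H]2C[C@@H](C)CC[C@@H]2C(C)(C)c2ccccc2)cc(OC)c1OCc1ccccc1 | intermediate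
6 | [4-(benzyloxy)-3-methoxyphenyl]methanol | COc1cc(CO)ccc1OCc1ccccc1 | starting material
7 | 1-(benzyloxy)-4-(chloromethyl)-2-methoxybenzene | COc1cc(CCl)ccc1OCc1ccccc1 | intermediate
8 | [4-(benzyloxy)-3-methoxybenzyl]magnesium chloride (not isolated) | COc1cc(C[Mg]Cl)ccc1OCc1ccccc1 | intermediate
9 | (1S,2R,5S)-8-phenylmenthyl (S,E)-2-[4-(benzyloxy)-3-methoxybenzyl]-4-[4-(benzyloxy)-3,5-dimethoxyphenyl]-2-hydroxybut-3-enoate | COc1cc(C[C@@](/C=C/c2cc(OC)c(OCc3ccccc3)c(OC)c2)(O)C(=O)O[C@H]2C[C@@H](C)CC[C@@H]2C(C)(C)c2ccccc2)ccc1OCc1ccccc1 | intermediate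
10 | (S,E)-2-[4-(benzyloxy)-3-methoxybenzyl]-4-[4-(benzyloxy)-3,5-dimethoxyphenyl]-2-hydroxybut-3-enoic acid | COc1cc(C[C@@](/C=C/c2cc(OC)c(OCc3ccccc3)c(OC)c2)(O)C(=O)O)ccc1OCc1ccccc1 | intermediate
11 | chloromethyl (S,E)-2-[4-(benzyloxy)-3-methoxybenzyl]-4-[4-(benzyloxy)-3,5-dimethoxyphenyl]-2-hydroxybut-3-enoate | COc1cc(C[C@@](/C=C/c2cc(OC)c(OCc3ccccc3)c(OC)c2)(O)C(=O)OCCl)ccc1OCc1ccccc1 | intermediate
12 | iodomethyl (S,E)-2-[4-(benzyloxy)-3-methoxybenzyl]-4-[4-(benzyloxy)-3,5-dimethoxyphenyl]-2-hydroxybut-3-enoate | COc1cc(C[C@@](/C=C/c2cc(OC)c(OCc3ccccc3)c(OC)c2)(O)C(=O)OCI)ccc1OCc1ccccc1 | intermediate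
13 | (3S,4S)-3-[4-(benzyloxy)-3-methoxybenzyl]-4-[4-(benzyloxy)-3,5-dimethoxybenzyl]-3-hydroxydihydrofuran-2(3H)-one | COc1cc(C[C@@]2(O)C(=O)OC[C@@H]2Cc2cc(OC)c(OCc3ccccc3)c(OC)c2)ccc1OCc1ccccc1 | intermediate
14 | (3S,4S)-3-hydroxy-3-(4-hydroxy-3-methoxybenzyl)-4-(4-hydroxy-3,5-dimethoxybenzyl)dihydrofuran-2(3H)-one | COc1cc(C[C@@]2(O)C(=O)OC[C@@H]2Cc2cc(OC)c(O)c(OC)c2)ccc1O | target

Total step count: 9. Longest linear sequence: 8 steps (steps 1, 2, 4, 5, 6, 7, 8 and 9, from aldehyde 1).

Steps most likely to fail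

Step 8. The stannane may transfer hydrogen to the (acyloxy)methyl radical before the ester rotates into its reactive s-cis form, returning a methyl ester, or the two faces of the alkene at C4 may be discriminated too weakly. The fallback sets out from 9 and comes back at 13, and forms the same C4–C5 bond in a temporary silicon-containing ring. The tertiary hydroxyl of 9 would be silylated with (bromomethyl)chlorodimethylsilane (imidazole, DMF) to the (bromomethyl)dimethylsilyl ether F1. Bu3SnH/AIBN in PhH should then close the 1,2-oxasilolane F2 by 5-exo-trig attack of the silylmethyl radical on the same styrene carbon (silicon-tethered Nishiyama–Stork cyclization). This mode carries no ester rotamer penalty, and the bulky 8-phenylmenthyl ester should turn the alkene terminus away from itself. Tamao–Fleming oxidation (KF, KHCO3, H2O2, THF/MeOH) should give the 2,4-dihydroxy ester F3, and lactonization with loss of the auxiliary (TsOH cat., PhH, reflux) should return 13.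

Step 4. Facial selectivity may erode, the Grignard reagent may add in conjugate fashion to the enone, or Wurtz coupling may consume the benzylic chloride while the reagent forms. The fallback sets out from 3 and comes back at 10 by self-regeneration of the stereocentre. Keto acid 3 would be reduced with a lactate dehydrogenase identified by a screen for the required sense of reduction (NADH, formate/formate dehydrogenase recycling) to the (S,E)-2-hydroxy acid F4. Condensation with pivalaldehyde (TsOH cat., pentane, water separator) should give the cis-dioxolanone F5. Its lithium enolate (LiN(SiMe3)2, THF, −78 °C) would be alkylated with 7 on the face opposite the tert-butyl group to give the benzylated dioxolanone F6. KOH in aqueous MeOH should then open the acetal to 10.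

Step 5. Saponification of the very hindered auxiliary ester may stall, or the tertiary allylic alcohol may ionise during acidification. The fallback sets out from 9 and comes back at 10. LiAlH4 (THF, 0 °C) should cleave the auxiliary reductively to the 1,2-diol F7. Parikh–Doering oxidation (SO3·pyridine, DMSO, i-Pr2NEt) should give the α-hydroxy aldehyde F8, and Pinnick oxidation (NaClO2, NaH2PO4, 2-methylbut-2-ene, t-BuOH/H2O) the acid 10.

Further compounds
F1 | step 8 | (1S,2R,5S)-8-phenylmenthyl (S,E)-2-[4-(benzyloxy)-3-methoxybenzyl]-4-[4-(benzyloxy)-3,5-dimethoxyphenyl]-2-{[(bromomethyl)dimethylsilyl]oxy}but-3-enoate | COc1cc(C[C@@](/C=C/c2cc(OC)c(OCc3ccccc3)c(OC)c2)(O[Si](C)(C)CBr)C(=O)O[C@H]2C[C@@H](C)CC[C@@H]2C(C)(C)c2ccccc2)ccc1OCc1ccccc1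
F2 | step 8 | (1S,2R,5S)-8-phenylmenthyl 5-[4-(benzyloxy)-3-methoxybenzyl]-4-[4-(benzyloxy)-3,5-dimethoxybenzyl]-2,2-dimethyl-1,2-oxasilolane-5-carboxylate (the two benzyl groups cis on the oxasilolane ring) | COc1cc(C[C@]2(C(=O)O[C@H]3C[C@@H](C)CC[C@@H]3C(C)(C)c3ccccc3)O[Si](C)(C)C[C@@H]2Cc2cc(OC)c(OCc3ccccc3)c(OC)c2)ccc1OCc1ccccc1
F3 | step 8 | (1S,2R,5S)-8-phenylmenthyl (2S,3S)-2-[4-(benzyloxy)-3-methoxybenzyl]-3-[4-(benzyloxy)-3,5-dimethoxybenzyl]-2,4-dihydroxybutanoate | COc1cc(C[C@@]([C@H](CO)Cc2cc(OC)c(OCc3ccccc3)c(OC)c2)(O)C(=O)O[C@H]2C[C@@H](C)CC[C@@H]2C(C)(C)c2ccccc2)ccc1OCc1ccccc1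
F4 | step 4 | (S,E)-4-[4-(benzyloxy)-3,5-dimethoxyphenyl]-2-hydroxybut-3-enoic acid | COc1cc(/C=C/[C@H](O)C(=O)O)cc(OC)c1OCc1ccccc1
F5 | step 4 | (2S,5S)-5-{(E)-2-[4-(benzyloxy)-3,5-dimethoxyphenyl]ethenyl}-2-tert-butyl-1,3-dioxolan-4-one | CC(C)(C)[C@H]1O[C@@H](/C=C/c2cc(OC)c(OCc3ccccc3)c(OC)c2)C(=O)O1
F6 | step 4 | (2S,5S)-5-[4-(benzyloxy)-3-methoxybenzyl]-5-{(E)-2-[4-(benzyloxy)-3,5-dimethoxyphenyl]ethenyl}-2-tert-butyl-1,3-dioxolan-4-one | CC(C)(C)[C@H]1O[C@@](Cc2ccc(OCc3ccccc3)c(OC)c2)(/C=C/c2cc(OC)c(OCc3ccccc3)c(OC)c2)C(=O)O1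
F7 | step 5 | (S,E)-2-[4-(benzyloxy)-3-methoxybenzyl]-4-[4-(benzyloxy)-3,5-dimethoxyphenyl]but-3-ene-1,2-diol | COc1cc(C[C@@](/C=C/c2cc(OC)c(OCc3ccccc3)c(OC)c2)(O)CO)ccc1OCc1ccccc1
F8 | step 5 | (S,E)-2-[4-(benzyloxy)-3-methoxybenzyl]-4-[4-(benzyloxy)-3,5-dimethoxyphenyl]-2-hydroxybut-3-enal | COc1cc(C[C@@](/C=C/c2cc(OC)c(OCc3ccccc3)c(OC)c2)(O)C=O)ccc1OCc1ccccc1
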